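**Strategy.** Ring C is disconnected across C3–C4 and O1–C2. The O1–C8a–C4a–C4 unit of ring A is treated as an ortho-quinone methide, and C2–C3 with ring B as an ortho-hydroxystyrene. This pairing is possible because the 2′-OH sits next to C1′ and can hydrogen-bond to a chiral phosphate. One acid-catalysed oxa-[4+2] annulation closes ring C, forms both bonds and sets C2 as S. The precursors are a 2-hydroxy-4,6-bis(silyloxy)benzaldehyde already carrying bromine and iodine at the future C8 and C6, activated in situ with trimethyl orthoformate, and 2-ethenyl-5-(triisopropylsilyloxy)phenol. C4 leaves the annulation as a methyl ether and becomes the ketone late.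

Key step: step 6

Remarks on the chemistry:
- After the annulation, electrophilic halogen would enter a per-silylated ring A at C8 first and would also attack the resorcinol-type ring B. Both halogens are therefore placed on the aldehyde, where only ring A exists: the first enters ortho to the free phenol (future C8), the second at the one position left (future C6).
- Which enantiomer of the acid catalyst leads to (2S) is assumed; a pilot run would settle it and the antipode would be used if needed. The 2,4-cis chroman is written; a trans isomer would be carried along, since C4 becomes the ketone.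
- The ketone is unveiled only after all basic and organometallic steps, because a flavanone can open to its chalcone under base and lose C2.

**Route**

Step 1
Reactants: 1 2,4,6-trihydroxybenzaldehyde
Product: 2 2-hydroxy-4,6-bis(triisopropylsilyloxy)benzaldehyde
Conditions: TIPSCl (2.1 equiv), imidazole, DMF, 0 °C → rt
Reagents that add atoms: triisopropylsilyl chloride, CC(C)[Si](Cl)(C(C)C)C(C)C
Why: Phenol silylation should stop at the bis-ether, because the last ortho-OH is held in a hydrogen bond to the aldehyde carbonyl and is the least nucleophilic of the three.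

Step 2
Reactants: 2 2-hydroxy-4,6-bis(triisopropylsilyloxy)benzaldehyde
Product: 3 3-bromo-2-hydroxy-4,6-bis(triisopropylsilyloxy)benzaldehyde
Conditions: NBS (1.0 equiv), MeCN, −20 → 0 °C
Reagents that add atoms: N-bromosuccinimide, O=C1CCC(=O)N1Br
Why: Electrophilic aromatic bromination should go to C3, ortho to the free chelated phenol, because C5 lies between two bulky silyl ethers; this carbon becomes C8.

Step 3
Reactants: 3 3-bromo-2-hydroxy-4,6-bis(triisopropylsilyloxy)benzaldehyde
Product: 4 3-bromo-2-hydroxy-5-iodo-4,6-bis(triisopropylsilyloxy)benzaldehyde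
Conditions: NIS (1.2 equiv), TFA (0.2 equiv), MeCN, 0 °C → rt
Reagents that add atoms: N-iodosuccinimide, O=C1CCC(=O)N1I
Why: Electrophilic aromatic iodination with acid-activated NIS takes the only ring position left, para to the free phenol, which fixes the pattern bromine at future C8 and iodine at future C6.

Step 4
Reactants: 5 2,4-dihydroxybenzaldehyde
Product: 6 2-hydroxy-4-(triisopropylsilyloxy)benzaldehyde
Conditions: TIPSCl (1.05 equiv), imidazole, CH2Cl2, 0 °C
Reagents that add atoms: triisopropylsilyl chloride, CC(C)[Si](Cl)(C(C)C)C(C)C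
Why: Selective silylation of the more acidic, non-chelated 4-OH, the ortho-OH being tied to the carbonyl by a hydrogen bond.

Step 5
Reactants: 6 2-hydroxy-4-(triisopropylsilyloxy)benzaldehyde
Product: 7 2-ethenyl-5-(triisopropylsilyloxy)phenol
Conditions: Ph3PCH3Br (2.5 equiv), KOtBu (2.4 equiv), THF, 0 °C → rt; used at once
Reagents that add atoms: methyltriphenylphosphonium bromide, C[P+](c1ccccc1)(c1ccccc1)c1ccccc1.[Br-]
Why: Wittig methylenation with excess ylide, the first equivalent being spent on the phenol, is the standard entry to ortho-hydroxystyrenes.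

Step 6
Reactants: 4 3-bromo-2-hydroxy-5-iodo-4,6-bis(triisopropylsilyloxy)benzaldehyde; 7 2-ethenyl-5-(triisopropylsilyloxy)phenol; 8 trimethyl orthoformate
Product: 11 (2S,4S)-8-bromo-2-[2-hydroxy-4-(triisopropylsilyloxy)phenyl]-6-iodo-4-methoxy-5,7-bis(triisopropylsilyloxy)chroman, via dimethyl acetal 9 (not isolated), via 4-methoxy ortho-quinone methide 10 (not isolated)
Conditions: 8 (1.5 equiv), (R)-TRIP [3,3′-bis(2,4,6-triisopropylphenyl)-1,1′-binaphthyl-2,2′-diyl hydrogen phosphate] (10 mol %), 5 Å MS, toluene, −20 °C → rt, 7 added slowly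
Reagents that add atoms: none
Why: Proposed new method: the acid turns 4 through acetal 9 into the 4-methoxy ortho-quinone methide 10, present as its oxocarbenium–phosphate ion pair; the terminal CH2 of styrene 7 attacks the methine carbon (C3–C4 bond) and the resulting C2 benzylic cation, stabilised by the 2′- and 4′-oxygens, is taken by the ring A phenol oxygen (O1–C2 bond), either as a concerted asynchronous inverse-electron-demand oxa-Diels–Alder reaction or in two steps. The closest known reaction types are chiral phosphoric acid-catalysed [4+2] cycloadditions of ortho-quinone methides with ortho-hydroxystyrenes to 2-arylchromans and the achiral acid-catalysed annulation of salicylaldehydes, orthoformates and styrenes to 4-alkoxy-2-arylchromans; their combination in an enantioselective form is new. Ring C closes as a six-membered ring in a formal [4+2] event, its last bond by attack of the phenol oxygen on the cationic C2 (6-exo-trig with respect to the quinone-methide form of that cation). C2 should be set by the catalyst, whose phosphate holds the oxocarbenium ion by ion pairing and the styrene by a hydrogen bond to its 2′-OH and so exposes one face of the alkene, while C4 follows from the endo-like cis arrangement and is erased later. The step needs enantiofacial control at C2, which rests on the free 2′-OH, and regiocontrol, which follows from polarity (nucleophilic CH2 to C4, phenol oxygen to the cation at C2). Friedel–Crafts attack on ring A is excluded because bromine and iodine occupy both of its free positions, and the same halogens should make the 4-methoxy group of 11 slower to ionise again under the acid.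

Step 7
Reactants: 11 (2S,4S)-8-bromo-2-[2-hydroxy-4-(triisopropylsilyloxy)phenyl]-6-iodo-4-methoxy-5,7-bis(triisopropylsilyloxy)chroman
Product: 12 (2S,4S)-8-bromo-6-iodo-4-methoxy-2-[2,4-bis(triisopropylsilyloxy)phenyl]-5,7-bis(triisopropylsilyloxy)chroman
Conditions: TIPSCl (1.5 equiv), imidazole, DMAP (cat.), DMF, 40 °C
Reagents that add atoms: triisopropylsilyl chloride, CC(C)[Si](Cl)(C(C)C)C(C)C
Why: Phenol silylation under conditions free of Lewis acid, so that the ionisable 4-methoxy group is untouched, caps the only free phenol before the cross-couplings and the oxidation.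

Step 8
Reactants: 13 3-methylbut-1-yne; 14 pinacolborane
Product: 15 (E)-4,4,5,5-tetramethyl-2-(3-methylbut-1-en-1-yl)-1,3,2-dioxaborolane
Conditions: Cp2Zr(H)Cl (5 mol %), Et3N (10 mol %), neat, sealed tube, 60 °C
Reagents that add atoms: none
Why: Zirconium hydride-catalysed hydroboration of a terminal alkyne is a syn addition with boron at the terminal carbon and should give the (E)-alkenylboronate only.

Step 9
Reactants: 12 (2S,4S)-8-bromo-6-iodo-4-methoxy-2-[2,4-bis(triisopropylsilyloxy)phenyl]-5,7-bis(triisopropylsilyloxy)chroman; 15 (E)-4,4,5,5-tetramethyl-2-(3-methylbut-1-en-1-yl)-1,3,2-dioxaborolane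
Product: 16 (2S,4S)-8-bromo-4-methoxy-6-[(E)-3-methylbut-1-en-1-yl]-2-[2,4-bis(triisopropylsilyloxy)phenyl]-5,7-bis(triisopropylsilyloxy)chroman
Conditions: PdCl2(dppf) (5 mol %), K3PO4 (3 equiv), 1,4-dioxane/H2O (5:1), 60 °C
Reagents that add atoms: none
Why: Suzuki–Miyaura coupling in which zerovalent palladium inserts into the C–I bond much faster than into C–Br, so only C6 should react, with retention of the alkene geometry of the boronate; the base-stable 4-methoxychroman cannot open at C2.

Step 10
Reactants: 16 (2S,4S)-8-bromo-4-methoxy-6-[(E)-3-methylbut-1-en-1-yl]-2-[2,4-bis(triisopropylsilyloxy)phenyl]-5,7-bis(triisopropylsilyloxy)chroman; 17 1-bromo-3-methylbut-2-ene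
Product: 19 (2S,4S)-4-methoxy-6-[(E)-3-methylbut-1-en-1-yl]-8-(3-methylbut-2-en-1-yl)-2-[2,4-bis(triisopropylsilyloxy)phenyl]-5,7-bis(triisopropylsilyloxy)chroman, via prenylzinc bromide 18 (not isolated)
Conditions: 17, Zn dust, LiCl, THF, 0 °C; then 16, Pd(OAc)2 (2 mol %), CPhos (4 mol %), THF, rt
Reagents that add atoms: none
Why: Negishi coupling at the one halide left, with a CPhos-ligated palladium catalyst of the kind known to join prenylzinc halides to aryl bromides through the unsubstituted allyl terminus, should give the linear prenyl group at C8.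

Step 11
Reactants: 19 (2S,4S)-4-methoxy-6-[(E)-3-methylbut-1-en-1-yl]-8-(3-methylbut-2-en-1-yl)-2-[2,4-bis(triisopropylsilyloxy)phenyl]-5,7-bis(triisopropylsilyloxy)chroman
Product: 20 (2S,4RS)-6-[(E)-3-methylbut-1-en-1-yl]-8-(3-methylbut-2-en-1-yl)-2-[2,4-bis(triisopropylsilyloxy)phenyl]-5,7-bis(triisopropylsilyloxy)chroman-4-ol
Conditions: CSA (10 mol %), THF/H2O (4:1), 0 °C → rt
Reagents that add atoms: water, O
Why: SN1 solvolysis of a benzylic methyl ether whose cation is stabilised by O1 and the 5- and 7-oxygens, so weak acid in wet THF should exchange OMe for OH without touching the aryl silyl ethers, the two alkenes or C2, and the loss of configuration at C4 does not matter.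

Step 12
Reactants: 20 (2S,4RS)-6-[(E)-3-methylbut-1-en-1-yl]-8-(3-methylbut-2-en-1-yl)-2-[2,4-bis(triisopropylsilyloxy)phenyl]-5,7-bis(triisopropylsilyloxy)chroman-4-ol
Product: 21 (2S)-6-[(E)-3-methylbut-1-en-1-yl]-8-(3-methylbut-2-en-1-yl)-2-[2,4-bis(triisopropylsilyloxy)phenyl]-5,7-bis(triisopropylsilyloxy)chroman-4-one
Conditions: Dess–Martin periodinane (1.5 equiv), NaHCO3, CH2Cl2, 0 °C → rt
Reagents that add atoms: none
Why: Dess–Martin oxidation of the secondary benzylic alcohol under buffered, non-basic conditions should converge both C4 epimers on the flavanone and leave C2 and the alkenes alone.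

Step 13
Reactants: 21 (2S)-6-[(E)-3-methylbut-1-en-1-yl]-8-(3-methylbut-2-en-1-yl)-2-[2,4-bis(triisopropylsilyloxy)phenyl]-5,7-bis(triisopropylsilyloxy)chroman-4-one
Product: 22 (2S)-2-(2,4-dihydroxyphenyl)-5,7-dihydroxy-6-[(E)-3-methylbut-1-en-1-yl]-8-(3-methylbut-2-en-1-yl)chroman-4-one
Conditions: TBAF (6 equiv), AcOH (6 equiv), THF, 0 °C → rt
Reagents that add atoms: none
Why: Fluoride cleavage of the four aryl silyl ethers, buffered with acetic acid so that no phenoxide or enolate can open ring C and racemise C2, should release the target.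

**Compound list**

1 | 2,4,6-trihydroxybenzaldehyde | O=Cc1c(O)cc(O)cc1O | starting material
2 | 2-hydroxy-4,6-bis(triisopropylsilyloxy)benzaldehyde | O=Cc1c(O)cc(O[Si](C(C)C)(C(C)C)C(C)C)cc1O[Si](C(C)C)(C(C)C)C(C)C | intermediate
3 | 3-bromo-2-hydroxy-4,6-bis(triisopropylsilyloxy)benzaldehyde | O=Cc1c(O)c(Br)c(O[Si](C(C)C)(C(C)C)C(C)C)cc1O[Si](C(C)C)(C(C)C)C(C)C | intermediate
4 | 3-bromo-2-hydroxy-5-iodo-4,6-bis(triisopropylsilyloxy)benzaldehyde | O=Cc1c(O)c(Br)c(O[Si](C(C)C)(C(C)C)C(C)C)c(I)c1O[Si](C(C)C)(C(C)C)C(C)C | intermediate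
5 | 2,4-dihydroxybenzaldehyde | O=Cc1ccc(O)cc1O | starting material
6 | 2-hydroxy-4-(triisopropylsilyloxy)benzaldehyde | O=Cc1ccc(O[Si](C(C)C)(C(C)C)C(C)C)cc1O | intermediate
7 | 2-ethenyl-5-(triisopropylsilyloxy)phenol | C=Cc1ccc(O[Si](C(C)C)(C(C)C)C(C)C)cc1O | intermediate
8 | trimethyl orthoformate | COC(OC)OC | starting material
9 | 2-bromo-6-(dimethoxymethyl)-4-iodo-3,5-bis(triisopropylsilyloxy)phenol (dimethyl acetal of 4; not isolated) | COC(OC)c1c(O)c(Br)c(O[Si](C(C)C)(C(C)C)C(C)C)c(I)c1O[Si](C(C)C)(C(C)C)C(C)C | intermediate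
10 | 2-bromo-4-iodo-6-(methoxymethylidene)-3,5-bis(triisopropylsilyloxy)cyclohexa-2,4-dien-1-one (4-methoxy ortho-quinone methide, acting as its O-protonated oxocarbenium–phosphate pair; not isolated) | COC=C1C(=O)C(Br)=C(O[Si](C(C)C)(C(C)C)C(C)C)C(I)=C1O[Si](C(C)C)(C(C)C)C(C)C | intermediate
11 | (2S,4S)-8-bromo-2-[2-hydroxy-4-(triisopropylsilyloxy)phenyl]-6-iodo-4-methoxy-5,7-bis(triisopropylsilyloxy)chroman | Brc1c(O[Si](C(C)C)(C(C)C)C(C)C)c(I)c(O[Si](C(C)C)(C(C)C)C(C)C)c2c1O[C@H](c1ccc(O[Si](C(C)C)(C(C)C)C(C)C)cc1O)C[C@@H]2OC | intermediate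
12 | (2S,4S)-8-bromo-6-iodo-4-methoxy-2-[2,4-bis(triisopropylsilyloxy)phenyl]-5,7-bis(triisopropylsilyloxy)chroman | Brc1c(O[Si](C(C)C)(C(C)C)C(C)C)c(I)c(O[Si](C(C)C)(C(C)C)C(C)C)c2c1O[C@H](c1ccc(O[Si](C(C)C)(C(C)C)C(C)C)cc1O[Si](C(C)C)(C(C)C)C(C)C)C[C@@H]2OC | intermediate
13 | 3-methylbut-1-yne | CC(C)C#C | starting material
14 | pinacolborane (4,4,5,5-tetramethyl-1,3,2-dioxaborolane) | CC1(C)OBOC1(C)C | starting material
15 | (E)-4,4,5,5-tetramethyl-2-(3-methylbut-1-en-1-yl)-1,3,2-dioxaborolane | CC(C)/C=C/B1OC(C)(C)C(C)(C)O1 | intermediate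
16 | (2S,4S)-8-bromo-4-methoxy-6-[(E)-3-methylbut-1-en-1-yl]-2-[2,4-bis(triisopropylsilyloxy)phenyl]-5,7-bis(triisopropylsilyloxy)chroman | Brc1c(O[Si](C(C)C)(C(C)C)C(C)C)c(/C=C/C(C)C)c(O[Si](C(C)C)(C(C)C)C(C)C)c2c1O[C@H](c1ccc(O[Si](C(C)C)(C(C)C)C(C)C)cc1O[Si](C(C)C)(C(C)C)C(C)C)C[C@@H]2OC | intermediate
17 | 1-bromo-3-methylbut-2-ene (prenyl bromide) | CC(C)=CCBr | starting material
18 | (3-methylbut-2-en-1-yl)zinc bromide (prenylzinc bromide; not isolated) | CC(C)=CC[Zn]Br | intermediate
19 | (2S,4S)-4-methoxy-6-[(E)-3-methylbut-1-en-1-yl]-8-(3-methylbut-2-en-1-yl)-2-[2,4-bis(triisopropylsilyloxy)phenyl]-5,7-bis(triisopropylsilyloxy)chroman | CC(C)=CCc1c(O[Si](C(C)C)(C(C)C)C(C)C)c(/C=C/C(C)C)c(O[Si](C(C)C)(C(C)C)C(C)C)c2c1O[C@H](c1ccc(O[Si](C(C)C)(C(C)C)C(C)C)cc1O[Si](C(C)C)(C(C)C)C(C)C)C[C@@H]2OC | intermediate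
20 | (2S,4RS)-6-[(E)-3-methylbut-1-en-1-yl]-8-(3-methylbut-2-en-1-yl)-2-[2,4-bis(triisopropylsilyloxy)phenyl]-5,7-bis(triisopropylsilyloxy)chroman-4-ol (C4 left undefined on purpose) | CC(C)=CCc1c(O[Si](C(C)C)(C(C)C)C(C)C)c(/C=C/C(C)C)c(O[Si](C(C)C)(C(C)C)C(C)C)c2c1O[C@H](c1ccc(O[Si](C(C)C)(C(C)C)C(C)C)cc1O[Si](C(C)C)(C(C)C)C(C)C)CC2O | intermediate
21 | (2S)-6-[(E)-3-methylbut-1-en-1-yl]-8-(3-methylbut-2-en-1-yl)-2-[2,4-bis(triisopropylsilyloxy)phenyl]-5,7-bis(triisopropylsilyloxy)chroman-4-one | CC(C)=CCc1c(O[Si](C(C)C)(C(C)C)C(C)C)c(/C=C/C(C)C)c(O[Si](C(C)C)(C(C)C)C(C)C)c2c1O[C@H](c1ccc(O[Si](C(C)C)(C(C)C)C(C)C)cc1O[Si](C(C)C)(C(C)C)C(C)C)CC2=O | intermediate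
22 | (2S)-2-(2,4-dihydroxyphenyl)-5,7-dihydroxy-6-[(E)-3-methylbut-1-en-1-yl]-8-(3-methylbut-2-en-1-yl)chroman-4-one (CNP0290067.1) | CC(C)=CCc1c(O)c(/C=C/C(C)C)c(O)c2c1O[C@H](c1ccc(O)cc1O)CC2=O | target

**Step count**

Total step count: 13. Longest linear sequence: 10 steps (1, 2, 3, 6, 7, 9, 10, 11, 12, 13).

**Steps most likely to fail**

1. Step 6 (proposed new method). The chiral acid may discriminate the two faces of the styrene poorly, the acid-sensitive styrene may add to itself faster than to the oxocarbenium ion, or the halogenated acetal may ionise too slowly with a weak acid. The fallback uses known chemistry and obtains the configuration by resolution instead of catalysis. It sets out from 4, 7 and 8, which are combined under an achiral acid of the kind established for this three-component annulation (Sc(OTf)3 or diphenyl phosphate, CH2Cl2, 0 °C). This should give 11 as a racemate with its mirror image, (2R,4R)-8-bromo-2-[2-hydroxy-4-(triisopropylsilyloxy)phenyl]-6-iodo-4-methoxy-5,7-bis(triisopropylsilyloxy)chroman F1. Preparative chromatography on a chiral stationary phase removes F1, and the route is rejoined at 11.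

2. Step 9. Oxidative addition and transmetalation at an iodide flanked by two silyloxy groups may be slow, which would lead to protodeiodination or to erosion of the iodide-over-bromide preference. The fallback replaces the cross-coupling by a carbonyl olefination and sets out from 12. Iodine–magnesium exchange (iPrMgCl·LiCl, THF, −40 °C; the bromide does not exchange) should give the C6 arylmagnesium chloride F2. Quenching with DMF should give (2S,4S)-8-bromo-4-methoxy-2-[2,4-bis(triisopropylsilyloxy)phenyl]-5,7-bis(triisopropylsilyloxy)chroman-6-carbaldehyde F3. Julia–Kocienski olefination of F3 with 5-[(2-methylpropyl)sulfonyl]-1-phenyl-1H-tetrazole and KN(SiMe3)2 (DME, −60 °C → rt) should build the (E)-alkene, and the route is rejoined at 16.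

3. Step 11. The C4 cation may lose a proton to give the flav-3-ene instead of being captured by water, or the electron-rich C6 alkene may be protonated. The fallback moves the exchange to a stage where no alkene is present and sets out from 12. Treatment with TsOH·H2O (THF/H2O, 40 °C) should give (2S,4RS)-8-bromo-6-iodo-2-[2,4-bis(triisopropylsilyloxy)phenyl]-5,7-bis(triisopropylsilyloxy)chroman-4-ol F4. Suzuki–Miyaura coupling with 15 under the conditions of step 9 should give (2S,4RS)-8-bromo-6-[(E)-3-methylbut-1-en-1-yl]-2-[2,4-bis(triisopropylsilyloxy)phenyl]-5,7-bis(triisopropylsilyloxy)chroman-4-ol F5. Negishi coupling with 18 under the conditions of step 10, with one extra equivalent for the free hydroxyl, rejoins the route at 20.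

**Further compounds**

F1 | step 6 | (2R,4R)-8-bromo-2-[2-hydroxy-4-(triisopropylsilyloxy)phenyl]-6-iodo-4-methoxy-5,7-bis(triisopropylsilyloxy)chroman | Brc1c(O[Si](C(C)C)(C(C)C)C(C)C)c(I)c(O[Si](C(C)C)(C(C)C)C(C)C)c2c1O[C@@H](c1ccc(O[Si](C(C)C)(C(C)C)C(C)C)cc1O)C[C@H]2OC
F2 | step 9 | [(2S,4S)-8-bromo-4-methoxy-2-[2,4-bis(triisopropylsilyloxy)phenyl]-5,7-bis(triisopropylsilyloxy)chroman-6-yl]magnesium chloride | Brc1c(O[Si](C(C)C)(C(C)C)C(C)C)c([Mg]Cl)c(O[Si](C(C)C)(C(C)C)C(C)C)c2c1O[C@H](c1ccc(O[Si](C(C)C)(C(C)C)C(C)C)cc1O[Si](C(C)C)(C(C)C)C(C)C)C[C@@H]2OC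
F3 | step 9 | (2S,4S)-8-bromo-4-methoxy-2-[2,4-bis(triisopropylsilyloxy)phenyl]-5,7-bis(triisopropylsilyloxy)chroman-6-carbaldehyde | Brc1c(O[Si](C(C)C)(C(C)C)C(C)C)c(C=O)c(O[Si](C(C)C)(C(C)C)C(C)C)c2c1O[C@H](c1ccc(O[Si](C(C)C)(C(C)C)C(C)C)cc1O[Si](C(C)C)(C(C)C)C(C)C)C[C@@H]2OC
F4 | step 11 | (2S,4RS)-8-bromo-6-iodo-2-[2,4-bis(triisopropylsilyloxy)phenyl]-5,7-bis(triisopropylsilyloxy)chroman-4-ol | Brc1c(O[Si](C(C)C)(C(C)C)C(C)C)c(I)c(O[Si](C(C)C)(C(C)C)C(C)C)c2c1O[C@H](c1ccc(O[Si](C(C)C)(C(C)C)C(C)C)cc1O[Si](C(C)C)(C(C)C)C(C)C)CC2O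
F5 | step 11 | (2S,4RS)-8-bromo-6-[(E)-3-methylbut-1-en-1-yl]-2-[2,4-bis(triisopropylsilyloxy)phenyl]-5,7-bis(triisopropylsilyloxy)chroman-4-ol | Brc1c(O[Si](C(C)C)(C(C)C)C(C)C)c(/C=C/C(C)C)c(O[Si](C(C)C)(C(C)C)C(C)C)c2c1O[C@H](c1ccc(O[Si](C(C)C)(C(C)C)C(C)C)cc1O[Si](C(C)C)(C(C)C)C(C)C)CC2O
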